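The route rests on disconnecting the chromanone's pyran ring at O1–C2 and C4–C4a, back to an aryl 1,1-dimethylpropargyl ether. In ring B, C4a is the only carbon without a substituent and lies ortho to C8a–O1, so a thermal propargyl Claisen shift from O1 can land only there; one heating step forms C4–C4a, remakes the O1–C2 bond and closes the 2,2-dimethyl-2H-chromene. Its precursor is the fully assembled tetra-O-benzyl diarylmethane: ring A with the (R)-2-methylbutanoyl ketone and methoxy group, ring B with the 2-methylbut-3-yn-2-yl ether on O1 and hydrogen at C4a. Hydration at benzylic C4, oxidation and hydrogenolysis then give the target.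

Key step: step 11

Remark: ring A is the acylphloroglucinol ring (C1 acyl, C2 OH, C3 Me, C4 OMe, C5 CH2, C6 OH); ring B and its pyran ring use chroman numbering (O1, C2, C3, C4, C4a, C5–C8, C8a). The only stereocenter (R, alpha to the ring A ketone) is bought in with acid 1 and never made or broken. Compounds 18 and 22 are isomers (C54H56O7). The carbinol carbon C4 of 23 is an uncontrolled epimer mixture that step 13 erases.

Step 1
Reactants: 1 (R)-2-methylbutanoic acid; 2 2-methylbenzene-1,3,5-triol
Product: 4 (2R)-2-methyl-1-(2,4,6-trihydroxy-3-methylphenyl)butan-1-one, via (R)-2-methylbutanoyl chloride 3 (not isolated)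
Conditions: (COCl)2, DMF (cat.), CH2Cl2, 0 °C to rt, concentrate; then 2, AlCl3, PhNO2–CH2Cl2, 0 °C to rt; aq. HCl work-up
Reagents that add atoms: none
Why: Friedel–Crafts C-acylation at one of the two equivalent free carbons of the strongly activated phloroglucinol ring should be clean, and the R center carried in from 1 is expected to survive because the acid chloride is made under neutral catalytic-DMF conditions and the acylation is kept at or below room temperature.

Step 2
Reactants: 4 (2R)-2-methyl-1-(2,4,6-trihydroxy-3-methylphenyl)butan-1-one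
Product: 5 (2R)-1-(2,6-dihydroxy-4-methoxy-3-methylphenyl)-2-methylbutan-1-one
Conditions: Me2SO4 (1.0 equiv), K2CO3, acetone, rt
Reagents that add atoms: dimethyl sulfate, COS(=O)(=O)OC
Why: Williamson O-methylation with one equivalent of dimethyl sulfate should select the 4-OH, which is para to the ketone, not hydrogen-bonded to the carbonyl and therefore the most acidic and most nucleophilic phenol (the selectivity behind aspidinol-type 4-O-methyl acylphloroglucinols).

Step 3
Reactants: 5 (2R)-1-(2,6-dihydroxy-4-methoxy-3-methylphenyl)-2-methylbutan-1-one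
Product: 6 2,4-dihydroxy-6-methoxy-5-methyl-3-[(2R)-2-methylbutanoyl]benzaldehyde
Conditions: POCl3, DMF, EtOAc, 0 °C to rt; then H2O, 40 °C
Reagents that add atoms: N,N-dimethylformamide, CN(C)C=O; water, O
Why: Vilsmeier–Haack formylation can only occur at C5, the single unsubstituted ring carbon, which is activated by two ortho oxygens and one para oxygen.

Step 4
Reactants: 6 2,4-dihydroxy-6-methoxy-5-methyl-3-[(2R)-2-methylbutanoyl]benzaldehyde
Product: 7 2,4-bis(benzyloxy)-6-methoxy-5-methyl-3-[(2R)-2-methylbutanoyl]benzaldehyde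
Conditions: BnBr, K2CO3, DMF, rt to 50 °C
Reagents that add atoms: benzyl bromide, BrCc1ccccc1
Why: Williamson benzylation in DMF caps both hydrogen-bonded phenols, and carbonate is far too weak a base to deprotonate the alpha-CH of the ketone, so the R center is not at risk.

Step 5
Reactants: 7 2,4-bis(benzyloxy)-6-methoxy-5-methyl-3-[(2R)-2-methylbutanoyl]benzaldehyde
Product: 8 (2R)-1-[2,6-bis(benzyloxy)-3-(hydroxymethyl)-4-methoxy-5-methylphenyl]-2-methylbutan-1-one
Conditions: NaBH4, THF–MeOH, −20 °C
Reagents that add atoms: none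
Why: Chemoselective borohydride reduction should touch only the aldehyde, because the ketone is alpha-branched, flanked by two benzyloxy groups and twisted out of the ring plane, which makes it much less electrophilic.

Step 6
Reactants: 9 methyl 3,5-dihydroxy-4-methylbenzoate
Product: 10 methyl 3,5-bis(benzyloxy)-4-methylbenzoate
Conditions: BnBr, K2CO3, DMF, 60 °C
Reagents that add atoms: benzyl bromide, BrCc1ccccc1
Why: Williamson benzylation of both phenols of a simple resorcinol ester is routine, and the ester is inert to K2CO3 in DMF.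

Step 7
Reactants: 10 methyl 3,5-bis(benzyloxy)-4-methylbenzoate
Product: 12 1-[3,5-bis(benzyloxy)-4-methylphenyl]ethan-1-one, via Weinreb amide 11 (not isolated)
Conditions: MeNHOMe·HCl, iPrMgCl, THF, −20 °C; then MeMgBr, 0 °C to rt
Reagents that add atoms: methylmagnesium bromide, C[Mg]Br
Why: Weinreb ketone synthesis in one flask: the magnesium amide of N,O-dimethylhydroxylamine converts the ester into amide 11, whose chelated tetrahedral adduct with MeMgBr holds until work-up and so stops the addition at the methyl ketone.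

Step 8
Reactants: 12 1-[3,5-bis(benzyloxy)-4-methylphenyl]ethan-1-one
Product: 14 3,5-bis(benzyloxy)-4-methylphenol, via 3,5-bis(benzyloxy)-4-methylphenyl acetate 13 (not isolated)
Conditions: mCPBA, TFA (cat.), CH2Cl2, rt; aq. NaHCO3 wash; then K2CO3 (cat.), MeOH, rt
Reagents that add atoms: meta-chloroperoxybenzoic acid, OOC(=O)c1cccc(Cl)c1
Why: Baeyer–Villiger oxidation of an aryl methyl ketone should give the aryl acetate because aryl migrates in preference to methyl (the corresponding aldehyde would suffer competing hydride migration on a ring without ortho or para donors), and mild methanolysis then frees the phenol.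

Step 9
Reactants: 8 (2R)-1-[2,6-bis(benzyloxy)-3-(hydroxymethyl)-4-methoxy-5-methylphenyl]-2-methylbutan-1-one; 14 3,5-bis(benzyloxy)-4-methylphenol
Product: 15 (2R)-1-[2,6-bis(benzyloxy)-3-{[2,4-bis(benzyloxy)-6-hydroxy-3-methylphenyl]methyl}-4-methoxy-5-methylphenyl]-2-methylbutan-1-one
Conditions: 14 (2 equiv), TsOH·H2O (10 mol%), CH2Cl2, 0 °C to rt
Reagents that add atoms: none
Why: Acid-catalysed Friedel–Crafts benzylation should work because carbinol 8 ionises readily to a benzylic cation stabilised by two ortho oxygens and one para oxygen, and phenol 14 offers two equivalent, highly nucleophilic carbons (ortho to OH, para to a benzyloxy group), with the excess of 14 holding back a second alkylation and the cold catalytic acid sparing the benzyl ethers and the R center.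

Step 10
Reactants: 15 (2R)-1-[2,6-bis(benzyloxy)-3-{[2,4-bis(benzyloxy)-6-hydroxy-3-methylphenyl]methyl}-4-methoxy-5-methylphenyl]-2-methylbutan-1-one; 16 2-methylbut-3-yn-2-ol
Product: 18 (2R)-1-[2,6-bis(benzyloxy)-3-({2,4-bis(benzyloxy)-3-methyl-6-[(2-methylbut-3-yn-2-yl)oxy]phenyl}methyl)-4-methoxy-5-methylphenyl]-2-methylbutan-1-one, via 2-methylbut-3-yn-2-yl trifluoroacetate 17 (not isolated)
Conditions: 16, (CF3CO)2O, DBU, MeCN, −5 °C; then 15, DBU, CuCl2·2H2O (cat.), MeCN, 0 °C
Reagents that add atoms: none
Why: Copper-catalysed propargylic etherification of the phenoxide by the tertiary propargylic trifluoroacetate (through a copper acetylide-derived electrophile) is the standard way to hindered aryl 1,1-dimethylpropargyl ethers, and O1 is the only free hydroxyl group in 15 because every other phenol is a benzyl ether.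

Step 11
Reactants: 18 (2R)-1-[2,6-bis(benzyloxy)-3-({2,4-bis(benzyloxy)-3-methyl-6-[(2-methylbut-3-yn-2-yl)oxy]phenyl}methyl)-4-methoxy-5-methylphenyl]-2-methylbutan-1-one
Product: 22 (2R)-1-[2,6-bis(benzyloxy)-3-{[5,7-bis(benzyloxy)-2,2,6-trimethyl-2H-chromen-8-yl]methyl}-4-methoxy-5-methylphenyl]-2-methylbutan-1-one, via allenyl dienone 19 (not isolated), via ortho-allenylphenol 20 (not isolated), via ortho-quinone methide 21 (not isolated)
Conditions: o-xylene (degassed), 140 °C, Ar
Reagents that add atoms: none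
Why: Aromatic propargyl Claisen rearrangement: a concerted (3,3) sigmatropic shift breaks the O1–C(Me)2 bond and joins the alkyne terminus (the future C4) to C4a, giving allenyl dienone 19, which tautomerises to ortho-allenylphenol 20. A 1,5-hydrogen shift from the phenolic OH to the central allene carbon then gives ortho-quinone methide 21, and a thermal six-electron oxa-electrocyclisation (disrotatory, oxygen onto the dimethyl-bearing terminus) closes the pyran ring and restores the O1–C2 bond and the aromatic ring. The closest known reaction type is the thermal conversion of aryl 1,1-dimethylpropargyl ethers into 2,2-dimethyl-2H-chromenes. No stereocenter is created, and the R center is only a spectator because the medium is neutral and free of Lewis acid. The selectivity needed is delivery of carbon to C4a and not to C8, and the substrate secures it: C8 carries the methylene bridge, so a shift there gives a dienone that cannot rearomatise and reverts, whereas the C4a adduct carries hydrogen, tautomerises and goes on.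

Step 12
Reactants: 22 (2R)-1-[2,6-bis(benzyloxy)-3-{[5,7-bis(benzyloxy)-2,2,6-trimethyl-2H-chromen-8-yl]methyl}-4-methoxy-5-methylphenyl]-2-methylbutan-1-one
Product: 23 (2R)-1-[2,6-bis(benzyloxy)-3-{[5,7-bis(benzyloxy)-4-hydroxy-2,2,6-trimethyl-3,4-dihydro-2H-chromen-8-yl]methyl}-4-methoxy-5-methylphenyl]-2-methylbutan-1-one (both C4 epimers)
Conditions: Co(acac)2 (cat.), PhSiH3, O2 (1 atm), THF, rt
Reagents that add atoms: dioxygen, O=O
Why: Mukaiyama hydration (cobalt hydride hydrogen-atom transfer, trapping by O2, reduction of the peroxide by the silane) adds H to C3 and oxygen to C4 because the intermediate radical is benzylic at C4; the new C4 stereocenter forms without control as both epimers, which is harmless since C4 becomes a carbonyl carbon in step 13.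

Step 13
Reactants: 23 (2R)-1-[2,6-bis(benzyloxy)-3-{[5,7-bis(benzyloxy)-4-hydroxy-2,2,6-trimethyl-3,4-dihydro-2H-chromen-8-yl]methyl}-4-methoxy-5-methylphenyl]-2-methylbutan-1-one (both C4 epimers)
Product: 24 5,7-bis(benzyloxy)-8-({2,4-bis(benzyloxy)-6-methoxy-5-methyl-3-[(2R)-2-methylbutanoyl]phenyl}methyl)-2,2,6-trimethyl-2,3-dihydro-4H-chromen-4-one
Conditions: Dess–Martin periodinane, CH2Cl2, 0 °C to rt
Reagents that add atoms: none
Why: Dess–Martin oxidation of the secondary benzylic alcohol is mild and nearly neutral, so both C4 epimers should converge on one chromanone without touching the benzyl ethers or the R center.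

Step 14
Reactants: 24 5,7-bis(benzyloxy)-8-({2,4-bis(benzyloxy)-6-methoxy-5-methyl-3-[(2R)-2-methylbutanoyl]phenyl}methyl)-2,2,6-trimethyl-2,3-dihydro-4H-chromen-4-one
Product: 25 5,7-dihydroxy-8-({2,4-dihydroxy-6-methoxy-5-methyl-3-[(2R)-2-methylbutanoyl]phenyl}methyl)-2,2,6-trimethyl-2,3-dihydro-4H-chromen-4-one
Conditions: H2 (1 atm), Pd/C, EtOAc–MeOH, rt
Reagents that add atoms: none
Why: Catalytic hydrogenolysis of the four benzyl aryl ethers under one atmosphere of hydrogen should leave the two chelated, hindered aryl ketones, the diarylmethane bridge and the R center untouched and give the target directly.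

Compound list
1 | (R)-2-methylbutanoic acid | CC[C@@H](C)C(=O)O | starting material
2 | 2-methylbenzene-1,3,5-triol | Cc1c(O)cc(O)cc1O | starting material
3 | (R)-2-methylbutanoyl chloride | CC[C@@H](C)C(=O)Cl | intermediate (not isolated)
4 | (2R)-2-methyl-1-(2,4,6-trihydroxy-3-methylphenyl)butan-1-one | CC[C@@H](C)C(=O)c1c(O)c(C)c(O)cc1O | intermediate
5 | (2R)-1-(2,6-dihydroxy-4-methoxy-3-methylphenyl)-2-methylbutan-1-one | CC[C@@H](C)C(=O)c1c(O)c(C)c(OC)cc1O | intermediate
6 | 2,4-dihydroxy-6-methoxy-5-methyl-3-[(2R)-2-methylbutanoyl]benzaldehyde | CC[C@@H](C)C(=O)c1c(O)c(C)c(OC)c(C=O)c1O | intermediate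
7 | 2,4-bis(benzyloxy)-6-methoxy-5-methyl-3-[(2R)-2-methylbutanoyl]benzaldehyde | CC[C@@H](C)C(=O)c1c(OCc2ccccc2)c(C)c(OC)c(C=O)c1OCc1ccccc1 | intermediate
8 | (2R)-1-[2,6-bis(benzyloxy)-3-(hydroxymethyl)-4-methoxy-5-methylphenyl]-2-methylbutan-1-one | CC[C@@H](C)C(=O)c1c(OCc2ccccc2)c(C)c(OC)c(CO)c1OCc1ccccc1 | intermediate
9 | methyl 3,5-dihydroxy-4-methylbenzoate | COC(=O)c1cc(O)c(C)c(O)c1 | starting material
10 | methyl 3,5-bis(benzyloxy)-4-methylbenzoate | COC(=O)c1cc(OCc2ccccc2)c(C)c(OCc2ccccc2)c1 | intermediate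
11 | 3,5-bis(benzyloxy)-N-methoxy-N,4-dimethylbenzamide (Weinreb amide) | CON(C)C(=O)c1cc(OCc2ccccc2)c(C)c(OCc2ccccc2)c1 | intermediate (not isolated)
12 | 1-[3,5-bis(benzyloxy)-4-methylphenyl]ethan-1-one | CC(=O)c1cc(OCc2ccccc2)c(C)c(OCc2ccccc2)c1 | intermediate
13 | 3,5-bis(benzyloxy)-4-methylphenyl acetate | CC(=O)Oc1cc(OCc2ccccc2)c(C)c(OCc2ccccc2)c1 | intermediate (not isolated)
14 | 3,5-bis(benzyloxy)-4-methylphenol | Cc1c(OCc2ccccc2)cc(O)cc1OCc1ccccc1 | intermediate
15 | (2R)-1-[2,6-bis(benzyloxy)-3-{[2,4-bis(benzyloxy)-6-hydroxy-3-methylphenyl]methyl}-4-methoxy-5-methylphenyl]-2-methylbutan-1-one | CC[C@@H](C)C(=O)c1c(OCc2ccccc2)c(C)c(OC)c(Cc2c(OCc3ccccc3)c(C)c(OCc3ccccc3)cc2O)c1OCc1ccccc1 | intermediate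
16 | 2-methylbut-3-yn-2-ol | CC(C)(O)C#C | starting material
17 | 2-methylbut-3-yn-2-yl trifluoroacetate | C#CC(C)(C)OC(=O)C(F)(F)F | intermediate (not isolated)
18 | (2R)-1-[2,6-bis(benzyloxy)-3-({2,4-bis(benzyloxy)-3-methyl-6-[(2-methylbut-3-yn-2-yl)oxy]phenyl}methyl)-4-methoxy-5-methylphenyl]-2-methylbutan-1-one | CC[C@@H](C)C(=O)c1c(OCc2ccccc2)c(C)c(OC)c(Cc2c(OCc3ccccc3)c(C)c(OCc3ccccc3)cc2OC(C)(C)C#C)c1OCc1ccccc1 | intermediate (key-step precursor)
19 | allenyl dienone: (2R)-1-[2,6-bis(benzyloxy)-3-{[2,4-bis(benzyloxy)-3-methyl-5-(3-methylbuta-1,2-dien-1-yl)-6-oxocyclohexa-1,3-dien-1-yl]methyl}-4-methoxy-5-methylphenyl]-2-methylbutan-1-one (both C4a epimers) | CC[C@@H](C)C(=O)c1c(OCc2ccccc2)c(C)c(OC)c(CC2=C(OCc3ccccc3)C(C)=C(OCc3ccccc3)C(C=C=C(C)C)C2=O)c1OCc1ccccc1 | intermediate (not isolated)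
20 | ortho-allenylphenol: (2R)-1-[2,6-bis(benzyloxy)-3-{[2,4-bis(benzyloxy)-6-hydroxy-3-methyl-5-(3-methylbuta-1,2-dien-1-yl)phenyl]methyl}-4-methoxy-5-methylphenyl]-2-methylbutan-1-one | CC[C@@H](C)C(=O)c1c(OCc2ccccc2)c(C)c(OC)c(Cc2c(OCc3ccccc3)c(C)c(OCc3ccccc3)c(C=C=C(C)C)c2O)c1OCc1ccccc1 | intermediate (not isolated)
21 | ortho-quinone methide: (2R)-1-[2,6-bis(benzyloxy)-3-{[2,4-bis(benzyloxy)-3-methyl-5-(3-methylbut-2-en-1-ylidene)-6-oxocyclohexa-1,3-dien-1-yl]methyl}-4-methoxy-5-methylphenyl]-2-methylbutan-1-one, Z at the exocyclic C4a=C4 bond (C3 cis to the C8a carbonyl) | CC[C@@H](C)C(=O)c1c(OCc2ccccc2)c(C)c(OC)c(CC2=C(OCc3ccccc3)C(C)=C(OCc3ccccc3)/C(=C/C=C(C)C)C2=O)c1OCc1ccccc1 | intermediate (not isolated)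
22 | (2R)-1-[2,6-bis(benzyloxy)-3-{[5,7-bis(benzyloxy)-2,2,6-trimethyl-2H-chromen-8-yl]methyl}-4-methoxy-5-methylphenyl]-2-methylbutan-1-one | CC[C@@H](C)C(=O)c1c(OCc2ccccc2)c(C)c(OC)c(Cc2c(OCc3ccccc3)c(C)c(OCc3ccccc3)c3c2OC(C)(C)C=C3)c1OCc1ccccc1 | intermediate (key-step product)
23 | (2R)-1-[2,6-bis(benzyloxy)-3-{[5,7-bis(benzyloxy)-4-hydroxy-2,2,6-trimethyl-3,4-dihydro-2H-chromen-8-yl]methyl}-4-methoxy-5-methylphenyl]-2-methylbutan-1-one (both C4 epimers) | CC[C@@H](C)C(=O)c1c(OCc2ccccc2)c(C)c(OC)c(Cc2c(OCc3ccccc3)c(C)c(OCc3ccccc3)c3c2OC(C)(C)CC3O)c1OCc1ccccc1 | intermediate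
24 | 5,7-bis(benzyloxy)-8-({2,4-bis(benzyloxy)-6-methoxy-5-methyl-3-[(2R)-2-methylbutanoyl]phenyl}methyl)-2,2,6-trimethyl-2,3-dihydro-4H-chromen-4-one | CC[C@@H](C)C(=O)c1c(OCc2ccccc2)c(C)c(OC)c(Cc2c(OCc3ccccc3)c(C)c(OCc3ccccc3)c3c2OC(C)(C)CC3=O)c1OCc1ccccc1 | intermediate
25 | 5,7-dihydroxy-8-({2,4-dihydroxy-6-methoxy-5-methyl-3-[(2R)-2-methylbutanoyl]phenyl}methyl)-2,2,6-trimethyl-2,3-dihydro-4H-chromen-4-one | CC[C@@H](C)C(=O)c1c(O)c(C)c(OC)c(Cc2c(O)c(C)c(O)c3c2OC(C)(C)CC3=O)c1O | target

Total step count: 14 steps.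
Longest linear sequence: 11 steps (steps 1–5, then 9–14, from 1 and 2). The ring B branch (steps 6–8) joins at step 9.

Steps most likely to fail

Step 11 (key step). The propargyl group may shift first to the bridge-bearing C8, and the blocked allenyl dienone may then be drained by an intramolecular Diels–Alder reaction instead of reverting. The tertiary ether may also fragment by elimination before it rearranges. The fallback sets out from phenol 15 and comes back at chromene 22. Phenol 15 would be condensed with 3-methylbut-2-enal under ethylenediammonium diacetate catalysis in hot toluene or xylene. Knoevenagel-type attack through C4a and loss of water should give the same ortho-quinone methide 21, which electrocyclises to 22. This is a formal (3+3) annulation that makes C4–C4a by condensation instead of a sigmatropic shift. No compound outside the list is made (F0).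

Step 9. A second benzylation may occur at the remaining free carbon of the phenol ring, the acid may strip benzyl ethers from the cation, or slow acid-catalysed enolisation may erode the R center. The fallback sets out from carbinol 8 (with phenol 14) and comes back at 15 without any acid. Carbinol 8 would be converted with MsCl, Et3N and LiCl in THF at 0 °C into the benzylic chloride, (2R)-1-[2,6-bis(benzyloxy)-3-(chloromethyl)-4-methoxy-5-methylphenyl]-2-methylbutan-1-one F1, used crude. Phenol 14 would be deprotonated with EtMgBr in toluene to bromomagnesium 3,5-bis(benzyloxy)-4-methylphenoxide F2. In this non-coordinating medium the metal-bound phenoxide should be alkylated by F1 at its ortho carbon (ortho-C-benzylation of a magnesium phenoxide), giving 15 after aqueous work-up.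

Step 1. Enolisation of the acid chloride (ketene formation) or of the aluminium-bound aryl ketone may partly racemise the R center, and a second acylation may compete. Enantiomeric purity would be checked on 4 before going on. The fallback sets out from 2 and 1 and comes back at 4, building the ketone by organometallic acylation. Triol 2 would be protected (MOMCl, iPr2NEt, CH2Cl2) as 1,3,5-tris(methoxymethoxy)-2-methylbenzene F3. Acid 1 would be coupled with MeNHOMe·HCl (EDC·HCl, iPr2NEt, CH2Cl2) to (2R)-N-methoxy-N,2-dimethylbutanamide F4. Directed ortho-lithiation of F3 with n-BuLi in THF at 0 °C, at a ring carbon flanked by two MOM ethers, would give 2,4,6-tris(methoxymethoxy)-3-methylphenyllithium F5. Adding F5 to F4 at −78 °C should give (2R)-2-methyl-1-[2,4,6-tris(methoxymethoxy)-3-methylphenyl]butan-1-one F6 through a chelated adduct that does not enolise. Methanolic HCl at rt would then remove the three acetals to give 4.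

Further compounds
F0 | step 11 | none | none
F1 | step 9 | (2R)-1-[2,6-bis(benzyloxy)-3-(chloromethyl)-4-methoxy-5-methylphenyl]-2-methylbutan-1-one | CC[C@@H](C)C(=O)c1c(OCc2ccccc2)c(C)c(OC)c(CCl)c1OCc1ccccc1
F2 | step 9 | bromomagnesium 3,5-bis(benzyloxy)-4-methylphenoxide | Cc1c(OCc2ccccc2)cc(O[Mg]Br)cc1OCc1ccccc1
F3 | step 1 | 1,3,5-tris(methoxymethoxy)-2-methylbenzene | Cc1c(OCOC)cc(OCOC)cc1OCOC
F4 | step 1 | (2R)-N-methoxy-N,2-dimethylbutanamide | CC[C@@H](C)C(=O)N(C)OC
F5 | step 1 | 2,4,6-tris(methoxymethoxy)-3-methylphenyllithium | [Li]c1c(OCOC)c(C)c(OCOC)cc1OCOC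
F6 | step 1 | (2R)-2-methyl-1-[2,4,6-tris(methoxymethoxy)-3-methylphenyl]butan-1-one | CC[C@@H](C)C(=O)c1c(OCOC)c(C)c(OCOC)cc1OCOC
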